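**Plan**

- Cuts: (a) the C-6(chromene)–CH2 bond, leaving the bridge carbon on the filicinic ring as a C-methyl group (4 + 9); (b) O-1–C-2 and C-4–C-4a of the pyran ring (phenol + prenal); (c) the three ring C–CH3 bonds of ring A and both aryl–C(=O) bonds, back to one acylphloroglucinol 3 and phloroglucinol.
- Forward: phloroglucinol → 3, which feeds both halves; 3 → 4 (dearomatised ring A); 3 → 5 → 8 → 9 (pyran ring closed on the oxygen next to the ketone because O-4 is blocked); then 4 + 9 → uliginosin B.
- Key idea (biomimetic): the CH2 bridge is not brought in as formaldehyde. It is a methionine-type C-methyl group of ring A that is oxidised to a quinone-methide-like exocyclic enone and captured by the chromene, so the electrophile and nucleophile roles are fixed by structure and no homodimer can form.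
- Enabling feature: the bridge carbon sits on C-4 of ring A between the enolised C-3–O and C-5–O (so CH3 → 2-methylene-1,3-dione is possible), and on C-6 of the chromene ring between the C-5 and C-7 hydroxyls, the only unsubstituted arene carbon.
- Stereochemistry: none to set; the target is achiral.

Key step: step 6

Remark on the chemistry: the target has no stereocentre and its ring olefin can only be cis, so there is no enantiomer to select. The β-triketone ring is written as the enol tautomer of the given SMILES; 4, 7, 10 and 11 are likewise drawn as one tautomer each, and 10 is racemic at its transient quaternary carbon.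

**Route**

Step 1
Reactants: 1 phloroglucinol; 2 isobutyryl chloride (2-methylpropanoyl chloride)
Product: 3 isobutyrylphloroglucinol, 2-methyl-1-(2,4,6-trihydroxyphenyl)propan-1-one
Conditions: AlCl3 (3.5 equiv), PhNO2, rt → 65 °C; aq. HCl work-up
Reagents that add atoms: none
Why: Friedel–Crafts C-acylation of the threefold-symmetric, highly activated arene should stop after one acyl group because the aluminium-chelated aryl ketone deactivates the ring, and symmetry allows only one product.

Step 2
Reactants: 3 isobutyrylphloroglucinol
Product: 4 C-methyl-isobutyrylfilicinic acid, 3,5-dihydroxy-4,6,6-trimethyl-2-(2-methylpropanoyl)cyclohexa-2,4-dien-1-one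
Conditions: NaOMe (4 equiv), MeI (3.2 equiv), MeOH, 0 °C → rt; acidify
Reagents that add atoms: iodomethane, CI
Why: Dearomative C-alkylation of the phloroglucinol polyanion (enolate C-methylation) should place two methyls on one free ring carbon and the third on the other, both possible orders converging on the same trione, with the limited amount of MeI holding the reaction before the tetramethyl stage; no stereocentre arises because the C-methyl carbon stays enolised.

Step 3
Reactants: 3 isobutyrylphloroglucinol
Product: 5 1-[2,6-dihydroxy-4-(methoxymethoxy)phenyl]-2-methylpropan-1-one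
Conditions: MOMCl (1.05 equiv), i-Pr2NEt (1.1 equiv), THF/CH2Cl2, −10 → 0 °C
Reagents that add atoms: chloromethyl methyl ether, COCCl
Why: Williamson-type O-alkylation with one equivalent of a hard electrophile should go to the 4-OH, which is the most acidic hydroxyl and the only one not held in a hydrogen bond to the ketone.

Step 4
Reactants: 5 1-[2,6-dihydroxy-4-(methoxymethoxy)phenyl]-2-methylpropan-1-one; 6 3-methylbut-2-enal (prenal)
Product: 8 1-[7-hydroxy-5-(methoxymethoxy)-2,2-dimethyl-2H-chromen-8-yl]-2-methylpropan-1-one, via vinyl ortho-quinone methide 7 (not isolated)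
Conditions: 6 (1.1 equiv), ethylenediammonium diacetate (0.2 equiv), toluene, 100–110 °C
Reagents that add atoms: none
Why: Amine-salt-catalysed Knoevenagel-type condensation followed by oxa-6π electrocyclisation (formal [3+3] chromene annulation) should give a single chromene, because in 5 the two free ring carbons and the two free hydroxyls are equivalent and O-4 is blocked, so the pyran oxygen must be the one next to the ketone; limiting the aldehyde guards against a second annulation.

Step 5
Reactants: 8 1-[7-hydroxy-5-(methoxymethoxy)-2,2-dimethyl-2H-chromen-8-yl]-2-methylpropan-1-one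
Product: 9 1-(5,7-dihydroxy-2,2-dimethyl-2H-chromen-8-yl)-2-methylpropan-1-one
Conditions: 3 M aq. HCl (cat.), MeOH, 45 °C
Reagents that add atoms: none
Why: Acid-catalysed acetal exchange (MOM ether methanolysis) should free the 5-OH under conditions that the chromene olefin and the aryl ketone tolerate.

Step 6
Reactants: 4 C-methyl-isobutyrylfilicinic acid; 9 1-(5,7-dihydroxy-2,2-dimethyl-2H-chromen-8-yl)-2-methylpropan-1-one
Product: 12 uliginosin B, via TEMPO alkoxyamine 10 (not isolated), via methylene trione 11 (not isolated)
Conditions: (i) 4 (1.3 equiv), TEMPO (1.3 equiv), Ag2O (1.0 equiv), THF, 0 °C → rt, dark; filter through Celite, evaporate; (ii) 9 (1.0 equiv), toluene, 70 °C, no added base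
Reagents that add atoms: TEMPO, CC1(C)CCCC(C)(C)N1[O] (atoms present in intermediate 10 only, none in 12)
Why: Proposed new method: Ag(I) should oxidise the enol of β-triketone 4 to a captodative carbon radical that TEMPO traps at the methyl-bearing ring carbon (α-oxyamination of a 1,3-dicarbonyl), and after removal of the silver, warming should cleave the weak tertiary C–ON bond with loss of the hydroxylamine from the methyl group, releasing slowly the 2-methylene-1,3-dione 11, the dearomatised analogue of an ortho-quinone methide and the same electrophile through which formaldehyde couplings of filicinic acids pass. The closest known reaction types are the TEMPO/Ag2O conversion of C-methyl acylfilicinic acids into such exocyclic enones with capture by alkenes in hetero-Diels–Alder reactions, and the conjugate (Friedel–Crafts-type) addition of acylphloroglucinols to alkylidene cyclohexanetriones; what is new is the interception of the oxidatively formed enone by an arene carbon to make the CH2 bridge. No ring closes and no stereocentre arises, since the quaternary carbon of 10 returns to sp2. The selectivities needed are cross- over homo-coupling and C-6 arylation over O-alkylation or [4+2] addition at the chromene olefin: 4 has no free nucleophilic ring carbon and 9 has no oxidisable methyl group, so only one pairing exists; C-6 of 9 is the only unsubstituted arene carbon and is flanked by two hydroxyls that can hydrogen-bond to the enone carbonyl and deliver the arene carbon to the CH2 terminus, after which rearomatisation makes the addition irreversible; slow release keeps the enone concentration low against self-dimerisation, and the oxidant is filtered off before the oxidation-sensitive phenol is added.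

**Compound list**

1 | phloroglucinol (benzene-1,3,5-triol) | Oc1cc(O)cc(O)c1 | starting material
2 | isobutyryl chloride (2-methylpropanoyl chloride) | CC(C)C(Cl)=O | starting material
3 | isobutyrylphloroglucinol, 2-methyl-1-(2,4,6-trihydroxyphenyl)propan-1-one | CC(C)C(=O)c1c(O)cc(O)cc1O | intermediate
4 | C-methyl-isobutyrylfilicinic acid, 3,5-dihydroxy-4,6,6-trimethyl-2-(2-methylpropanoyl)cyclohexa-2,4-dien-1-one | CC(C)C(=O)C1=C(O)C(C)=C(O)C(C)(C)C1=O | intermediate
5 | 1-[2,6-dihydroxy-4-(methoxymethoxy)phenyl]-2-methylpropan-1-one | CC(C)C(=O)c1c(O)cc(OCOC)cc1O | intermediate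
6 | 3-methylbut-2-enal (prenal) | CC(C)=CC=O | starting material
7 | 3-hydroxy-5-(methoxymethoxy)-6-(3-methylbut-2-enylidene)-2-(2-methylpropanoyl)cyclohexa-2,4-dien-1-one | CC(C)C(=O)C1=C(O)C=C(OCOC)C(=CC=C(C)C)C1=O | intermediate (not isolated)
8 | 1-[7-hydroxy-5-(methoxymethoxy)-2,2-dimethyl-2H-chromen-8-yl]-2-methylpropan-1-one | CC(C)C(=O)c1c(O)cc(OCOC)c2C=CC(C)(C)Oc12 | intermediate
9 | 1-(5,7-dihydroxy-2,2-dimethyl-2H-chromen-8-yl)-2-methylpropan-1-one | CC(C)C(=O)c1c(O)cc(O)c2C=CC(C)(C)Oc12 | intermediate
10 | 3-hydroxy-4,6,6-trimethyl-2-(2-methylpropanoyl)-4-[(2,2,6,6-tetramethylpiperidin-1-yl)oxy]cyclohex-2-ene-1,5-dione (racemic) | CC(C)C(=O)C1=C(O)C(C)(ON2C(C)(C)CCCC2(C)C)C(=O)C(C)(C)C1=O | intermediate (not isolated)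
11 | 3-hydroxy-6,6-dimethyl-4-methylidene-2-(2-methylpropanoyl)cyclohex-2-ene-1,5-dione | CC(C)C(=O)C1=C(O)C(=C)C(=O)C(C)(C)C1=O | intermediate (not isolated)
12 | uliginosin B, 3,5-dihydroxy-4-{[5,7-dihydroxy-2,2-dimethyl-8-(2-methylpropanoyl)-2H-chromen-6-yl]methyl}-6,6-dimethyl-2-(2-methylpropanoyl)cyclohexa-2,4-dien-1-one | CC(C)C(=O)C1=C(O)C(Cc2c(O)c3c(c(C(=O)C(C)C)c2O)OC(C)(C)C=C3)=C(O)C(C)(C)C1=O | target

**Totals**

Total step count: 6. Longest linear sequence: 5 steps (steps 1, 3, 4, 5, 6); the other branch is steps 1, 2, 6.

**Steps most likely to fail**

Step 6 (proposed new method). The hydroxylamine may already be lost during the oxidation stage, so that the enone condenses with itself before the phenol is present. Carried-over oxidant may attack the phenol, or the enone may add across the chromene olefin in a [4+2] sense instead of arylating C-6. The fallback gives up the oxidation and brings the bridge carbon in at the formaldehyde level by known chemistry. It sets out from 3: C-dimethylation (NaOMe, MeI 2.1 equiv, MeOH) should stop at isobutyrylfilicinic acid F1. Aminomethylation of its one free ring carbon with Eschenmoser's salt (CH2Cl2, rt) should give the Mannich base 4-[(dimethylamino)methyl]-isobutyrylfilicinic acid F2. Heating F2 with 9 (dioxane, 80–100 °C) should expel dimethylamine, form enone 11 without any oxidant and give the same conjugate addition. The fallback comes back to the route at 12.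

Step 3. Over-alkylation to a bis-MOM ether and incomplete discrimination between the para and the chelated ortho hydroxyls would erode the regiocontrol on which step 4 depends. The fallback avoids selective protection and builds the pyran from the oxygen side. It sets out from 3: excess MOMCl/i-Pr2NEt should protect the para and one ortho hydroxyl, giving 1-[2-hydroxy-4,6-bis(methoxymethoxy)phenyl]-2-methylpropan-1-one F3 with a single chelated OH left. O-Alkylation of that OH with 3-chloro-3-methylbut-1-yne (K2CO3, KI, cat. CuI, DMF, 60 °C) should give the aryl 1,1-dimethylpropargyl ether 1-[2,4-bis(methoxymethoxy)-6-(2-methylbut-3-yn-2-yloxy)phenyl]-2-methylpropan-1-one F4. Thermolysis (N,N-diethylaniline, 170 °C) should cause propargyl Claisen rearrangement to the only free ortho carbon, 1,5-hydrogen shift and oxa-6π closure to 1-[5,7-bis(methoxymethoxy)-2,2-dimethyl-2H-chromen-8-yl]-2-methylpropan-1-one F5, the ether oxygen necessarily becoming O-1 next to the acyl-bearing carbon. HCl/MeOH then removes both MOM groups. The fallback comes back to the route at 9 and also bypasses step 4.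

Step 2. Methylation is statistical, so under-methylation, over-methylation to the tetramethyl trione and O-methylation may leave little of the trimethyl compound. The fallback buys the future bridge carbon already attached to the arene. It sets out from 2 and purchased 2,4,6-trihydroxytoluene F6: Friedel–Crafts acylation (AlCl3, PhNO2, 65 °C) should give 2-methyl-1-(2,4,6-trihydroxy-3-methylphenyl)propan-1-one F7. Geminal C-dimethylation of its single free ring carbon (NaOMe, MeI 2.1 equiv, MeOH) is then the only dearomatising pathway. The fallback comes back to the route at 4.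

**Further compounds**

F1 | step 6 | isobutyrylfilicinic acid, 3,5-dihydroxy-6,6-dimethyl-2-(2-methylpropanoyl)cyclohexa-2,4-dien-1-one | CC(C)C(=O)C1=C(O)C=C(O)C(C)(C)C1=O
F2 | step 6 | 4-[(dimethylamino)methyl]-3,5-dihydroxy-6,6-dimethyl-2-(2-methylpropanoyl)cyclohexa-2,4-dien-1-one | CC(C)C(=O)C1=C(O)C(CN(C)C)=C(O)C(C)(C)C1=O
F3 | step 3 | 1-[2-hydroxy-4,6-bis(methoxymethoxy)phenyl]-2-methylpropan-1-one | CC(C)C(=O)c1c(O)cc(OCOC)cc1OCOC
F4 | step 3 | 1-[2,4-bis(methoxymethoxy)-6-(2-methylbut-3-yn-2-yloxy)phenyl]-2-methylpropan-1-one | CC(C)C(=O)c1c(OCOC)cc(OCOC)cc1OC(C)(C)C#C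
F5 | step 3 | 1-[5,7-bis(methoxymethoxy)-2,2-dimethyl-2H-chromen-8-yl]-2-methylpropan-1-one | CC(C)C(=O)c1c(OCOC)cc(OCOC)c2C=CC(C)(C)Oc12
F6 | step 2 | 2,4,6-trihydroxytoluene (2-methylphloroglucinol, purchased starting material of the fallback) | Cc1c(O)cc(O)cc1O
F7 | step 2 | 2-methyl-1-(2,4,6-trihydroxy-3-methylphenyl)propan-1-one | CC(C)C(=O)c1c(O)cc(O)c(C)c1O
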